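**Retrosynthetic overview**

1. Target 20 ⇐ diol 18 by double acetylation (last step).
2. 18 ⇐ open-chain trienediol 17: rings A and B close in one operation from the isopropenyl end (C4–C5 bond, ring A, then C9–C10 bond, ring B; proton loss gives the 7,8-alkene). The (R)-carbinol at C2 steers C5, C9 and C10.
3. 17 ⇐ vinyl iodide 10 + dienol 15 (C5–C6 bond; diene hydroboration, then B-alkyl Suzuki coupling).
4. 10 ⇐ (R)-epichlorohydrin 1 (C1–C3 and the C2 stereocentre) + isopropenyl Grignard 2 + acetylide 4 + Me3Al 7; 15 ⇐ (S)-citronellol 11 (C13 stereocentre) by allylic oxidation and methylenation.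

Assumption: positions are quoted in labdane numbering (ring A = C1–C5 and C10, ring B = C5–C10, oxygen on C2, gem-dimethyl on C4, side chain C11–C15 on C9), in which the target is (2R,5R,9R,10R,13S); only reagents that put non-hydrogen atoms into a product are numbered as starting materials.

**Route**

Step 1
Reactants: 1 (R)-epichlorohydrin; 2 isopropenylmagnesium bromide
Product: 3 (2R)-1-chloro-4-methylpent-4-en-2-ol
Conditions: CuI (10 mol%), THF, −40 → −20 °C; aq. NH4Cl
Reagents that add atoms: isopropenylmagnesium bromide (2), CC(=C)[Mg]Br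
Why: Copper-catalysed Grignard opening of the epoxide at its unsubstituted carbon (SN2) breaks no bond to the stereocentre, so the (R) centre of 1 is carried unchanged into what becomes C2.

Step 2
Reactants: 3 (2R)-1-chloro-4-methylpent-4-en-2-ol; 4 lithium acetylide–ethylenediamine complex
Product: 6 (4R)-6-methylhept-6-en-1-yn-4-ol, via (2R)-2-(2-methylallyl)oxirane 5 (not isolated)
Conditions: LiC≡CH·H2NCH2CH2NH2 (2.5 equiv), DMSO, 0 °C → rt
Reagents that add atoms: lithium acetylide–ethylenediamine complex (4), [Li+].[C-]#C.NCCN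
Why: The first equivalent of acetylide closes the chlorohydrin to the terminal epoxide (intramolecular Williamson reaction) and the second opens it at CH2 (SN2 epoxide opening), neither event touching the C–O stereocentre.

Step 3
Reactants: 6 (4R)-6-methylhept-6-en-1-yn-4-ol; 7 trimethylaluminium; 8 iodine
Product: 10 (1E,4R)-1-iodo-2,6-dimethylhepta-1,6-dien-4-ol, via O-aluminated (E)-alkenyldimethylalane 9 (not isolated)
Conditions: Me3Al (3 equiv), Cp2ZrCl2 (25 mol%), CH2Cl2, 0 °C → rt; then I2, THF, −30 → 0 °C; aq. Na2S2O3, Rochelle salt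
Reagents that add atoms: trimethylaluminium (7), C[Al](C)C; iodine (8), II
Why: Negishi zirconium-catalysed carboalumination adds CH3 and Al syn across the terminal alkyne with Al on the terminal carbon, and iodinolysis with retention fixes the (E)-trisubstituted vinyl iodide, while the 1,1-disubstituted alkene does not carbometalate under these conditions.

Step 4
Reactants: 11 (S)-citronellol; 12 selenium dioxide
Product: 13 (2E,6S)-8-hydroxy-2,6-dimethyloct-2-enal
Conditions: SeO2 (1.1 equiv), EtOH, reflux
Reagents that add atoms: selenium dioxide (12), O=[Se]=O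
Why: Riley allylic oxidation (ene reaction then [2,3]-sigmatropic shift) is selective for the (E)-methyl of the trisubstituted alkene and with stoichiometric SeO2 at reflux runs on to the (E)-enal, the remote methyl stereocentre taking no part.

Step 5
Reactants: 13 (2E,6S)-8-hydroxy-2,6-dimethyloct-2-enal; 14 methyltriphenylphosphonium bromide
Product: 15 (3S,6E)-3,7-dimethylnona-6,8-dien-1-ol
Conditions: Ph3PCH3Br (2.3 equiv), KOt-Bu (2.2 equiv), THF, 0 °C → rt
Reagents that add atoms: methyltriphenylphosphonium bromide (14), C[P+](c1ccccc1)(c1ccccc1)c1ccccc1.[Br-]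
Why: Wittig methylenation of the enal gives the (E)-1,3-diene without disturbing the trisubstituted alkene geometry, the second equivalent of ylide covering the free hydroxyl.

Step 6
Reactants: 15 (3S,6E)-3,7-dimethylnona-6,8-dien-1-ol; 10 (1E,4R)-1-iodo-2,6-dimethylhepta-1,6-dien-4-ol
Product: 17 (3S,6E,10E,13R)-3,7,11,15-tetramethylhexadeca-6,10,15-triene-1,13-diol, via O,C-bis(9-borabicyclononyl) adduct 16 (not isolated)
Conditions: 15 (1.3 equiv), 9-BBN (2.6 equiv), THF, 0 °C → rt; aq. Cs2CO3 (destroys residual B–H); then 10, PdCl2(dppf) (5 mol%), AsPh3, DMF, rt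
Reagents that add atoms: none
Why: 9-BBN hydroborates only the terminal carbon of the conjugated diene (anti-Markovnikov), and the B-alkyl Suzuki–Miyaura coupling joins this sp3 carbon to the vinyl iodide with retention of the (E) geometry, giving the 1,5-diene with both stereocentres untouched.

Step 7
Reactants: 17 (3S,6E,10E,13R)-3,7,11,15-tetramethylhexadeca-6,10,15-triene-1,13-diol
Product: 18 (2R,4aR,8R,8aR)-8-[(3S)-5-hydroxy-3-methylpentyl]-4,4,7,8a-tetramethyl-1,2,3,4,4a,5,8,8a-octahydronaphthalen-2-ol
Conditions: CoC32H46N2O2 [N,N′-bis(3,5-di-tert-butylsalicylidene)ethane-1,2-diaminato complex of divalent cobalt] (5 mol%), N-fluoro-2,4,6-trimethylpyridinium triflate (1.3 equiv), PhSiH3 (1.3 equiv), (CF3)2CHOH, 0.02 M, 0 °C → rt; then K2CO3, MeOH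
Reagents that add atoms: none
Why: Proposed new method: cobalt-hydride hydrogen-atom transfer picks the 1,1-disubstituted alkene over the two trisubstituted ones, the tertiary C4 radical is oxidised by the cobalt/N-fluoropyridinium couple to a cation (radical–polar crossover) that closes ring A onto the C5=C10 alkene and ring B onto the C8=C9 alkene through a chair–chair array of the two (E)-alkenes (trans ring fusion, equatorial side chain) in which the C2 carbinol sits equatorial to avoid the two axial methyls, so C5, C10 and C9 (4a, 8a and 8 in the name) are all set (R) from the (R)-carbinol, and loss of a C7 proton gives the 7,8-alkene (an exocyclic isomer would be re-activated by the same catalyst); the closest known reaction type is the cobalt-salen hydrogen-atom-transfer-initiated radical–polar crossover bicyclisation of arene-terminated polyenes, here ended by proton loss and steered by a resident carbinol.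

Step 8
Reactants: 18 (2R,4aR,8R,8aR)-8-[(3S)-5-hydroxy-3-methylpentyl]-4,4,7,8a-tetramethyl-1,2,3,4,4a,5,8,8a-octahydronaphthalen-2-ol; 19 acetic anhydride
Product: 20 (2R,4aR,8R,8aR)-8-[(3S)-5-acetoxy-3-methylpentyl]-4,4,7,8a-tetramethyl-1,2,3,4,4a,5,8,8a-octahydronaphthalen-2-yl acetate (CNP0220683.1)
Conditions: Ac2O (4 equiv), pyridine, DMAP (cat.), CH2Cl2, rt
Reagents that add atoms: acetic anhydride (19), CC(=O)OC(C)=O
Why: DMAP-catalysed acyl transfer esterifies the primary and the equatorial secondary hydroxyl without touching any stereocentre or the ring alkene.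

**Compound list**

1 | (R)-epichlorohydrin, (2R)-2-(chloromethyl)oxirane | ClC[C@H]1CO1 | starting material
2 | isopropenylmagnesium bromide (THF solution) | CC(=C)[Mg]Br | starting material
3 | (2R)-1-chloro-4-methylpent-4-en-2-ol | ClC[C@H](O)CC(C)=C | intermediate
4 | lithium acetylide–ethylenediamine complex | [Li+].[C-]#C.NCCN | starting material
5 | (2R)-2-(2-methylprop-2-en-1-yl)oxirane | C=C(C)C[C@@H]1CO1 | intermediate
6 | (4R)-6-methylhept-6-en-1-yn-4-ol | C#CC[C@H](O)CC(C)=C | intermediate
7 | trimethylaluminium | C[Al](C)C | starting material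
8 | iodine | II | starting material
9 | [(1E,4R)-4-(dimethylaluminiooxy)-2,6-dimethylhepta-1,6-dien-1-yl]dimethylaluminium (Al cis to the C2 methyl) | C[Al](C)/C=C(\C)C[C@H](O[Al](C)C)CC(C)=C | intermediate
10 | (1E,4R)-1-iodo-2,6-dimethylhepta-1,6-dien-4-ol | I/C=C(\C)C[C@H](O)CC(C)=C | intermediate
11 | (S)-(−)-citronellol, (3S)-3,7-dimethyloct-6-en-1-ol | OCC[C@@H](C)CCC=C(C)C | starting material
12 | selenium dioxide | O=[Se]=O | starting material
13 | (2E,6S)-8-hydroxy-2,6-dimethyloct-2-enal | OCC[C@@H](C)CC/C=C(\C)C=O | intermediate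
14 | methyltriphenylphosphonium bromide | C[P+](c1ccccc1)(c1ccccc1)c1ccccc1.[Br-] | starting material
15 | (3S,6E)-3,7-dimethylnona-6,8-dien-1-ol | OCC[C@@H](C)CC/C=C(\C)C=C | intermediate
16 | 9-{[(3S,6E)-9-(9-borabicyclo[3.3.1]nonan-9-yl)-3,7-dimethylnon-6-en-1-yl]oxy}-9-borabicyclo[3.3.1]nonane | C1CCC2CCCC1B2OCC[C@@H](C)CC/C=C(\C)CCB1C2CCCC1CCC2 | intermediate
17 | (3S,6E,10E,13R)-3,7,11,15-tetramethylhexadeca-6,10,15-triene-1,13-diol | OCC[C@@H](C)CC/C=C(\C)CC/C=C(\C)C[C@H](O)CC(C)=C | intermediate
18 | (2R,4aR,8R,8aR)-8-[(3S)-5-hydroxy-3-methylpentyl]-4,4,7,8a-tetramethyl-1,2,3,4,4a,5,8,8a-octahydronaphthalen-2-ol | OCC[C@@H](C)CC[C@@H]1C(C)=CC[C@@H]2C(C)(C)C[C@@H](O)C[C@@]12C | intermediate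
19 | acetic anhydride | CC(=O)OC(C)=O | starting material
20 | (2R,4aR,8R,8aR)-8-[(3S)-5-acetoxy-3-methylpentyl]-4,4,7,8a-tetramethyl-1,2,3,4,4a,5,8,8a-octahydronaphthalen-2-yl acetate | CC(=O)OCC[C@@H](C)CC[C@@H]1C(C)=CC[C@@H]2C(C)(C)C[C@@H](OC(C)=O)C[C@@]12C | target

**Step count and risks**

Total steps: 8 (steps 1–3 make fragment 10, steps 4–5 make fragment 15, steps 6–8 couple, cyclise and acetylate). Longest linear sequence: 6 steps (1 → 3 → 6 → 10 → 17 → 18 → 20).

Most likely to fail, first: step 7. The C4 cation may be caught by the C2 hydroxyl as a 2,2-dimethyloxetane, may lose a proton early to give an unreactive trisubstituted alkene, or the cascade may end as a mixture of 7,8-, 8,9- and exocyclic alkenes (separable on AgNO3-impregnated silica). The fallback sets out from 17: Mukaiyama hydration (Co(acac)2, PhSiH3, O2, i-PrOH, rt), selective for the 1,1-disubstituted alkene, gives (3S,6E,10E,13S)-3,7,11,15-tetramethylhexadeca-6,10-diene-1,13,15-triol F1. Its tertiary carbinol is then ionised with SnCl4 (CH2Cl2, −78 °C) in a classical Lewis-acid cation–olefin bicyclisation from a defined initiator, and the fallback comes back to the route at 18.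

Second: step 6. The two free hydroxyls consume borane, any residual B–H can attack the isopropenyl group of 10, and the vinylpalladium species could close onto that isopropenyl group in a Heck reaction. The fallback sets out from 15: hydroboration with 9-BBN followed by iodinolysis (I2, NaOMe, MeOH) gives (3S,6E)-9-iodo-3,7-dimethylnon-6-en-1-ol F2. F2 is joined to 10 by nickel-catalysed reductive cross-electrophile coupling (NiBr2·MeOCH2CH2OMe, 4,4′-di-tert-butyl-2,2′-bipyridine, Zn dust, N,N-dimethylacetamide, rt), which needs neither an organoboron partner nor base, and the fallback comes back at 17. It still relies on the diene hydroboration, so it answers a failure of the palladium coupling only.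

Third: step 4. The SeO2 oxidation may stop at the allylic alcohol or give a low yield with selenium-containing by-products. The fallback sets out from 11: ozonolysis (O3, CH2Cl2/MeOH, −78 °C; then PPh3) gives (4S)-6-hydroxy-4-methylhexanal F3. Wittig olefination of F3 with the stabilised ylide 2-(triphenylphosphoranylidene)propanal (toluene, 80 °C) builds the (E)-2-methyl-enal directly, and the fallback comes back at 13.

**Further compounds**

F1 | step 7 | (3S,6E,10E,13S)-3,7,11,15-tetramethylhexadeca-6,10-diene-1,13,15-triol | OCC[C@@H](C)CC/C=C(\C)CC/C=C(\C)C[C@H](O)CC(C)(C)O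
F2 | step 6 | (3S,6E)-9-iodo-3,7-dimethylnon-6-en-1-ol | OCC[C@@H](C)CC/C=C(\C)CCI
F3 | step 4 | (4S)-6-hydroxy-4-methylhexanal | OCC[C@@H](C)CCC=O
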